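## The problem

The target 21 is 2-(3,5-dihydroxy-4-methoxyphenyl)-5-hydroxy-3,7-dimethoxy-8-methyl-4H-chromen-4-one (flavone numbering is used throughout). Ring A carries OH at C5, H at C6, OMe at C7 and CH3 at C8, and is fused through C4a and C8a to pyranone ring C, which bears an enol-ether methoxy at C3 and ring B at C2. The molecule has no stereocentre, so nothing has to be set or relayed; the difficulty is regiochemical. The ring A ketone carbon C4a has two ortho carbons, C5 and C8a, and both are oxygenated in the target. A classical cyclodehydration of a 2,6-dioxygenated aryl diketone can therefore close through either oxygen and give the 6-methyl or the 8-methyl flavone, and acid can interconvert the two by ring opening and reclosure. Three phenols (C5, C3', C5') stand beside three methyl ethers (C3, C7, C4'), so the phenols need a mask that comes off without touching a methyl ether. The C3 methoxy next to the C4 carbonyl is prone to chelation-assisted cleavage by boron or aluminium halides, and the free 3,5-dihydroxy-4-methoxyphenyl ring is easily oxidised in base and air; the phenols are therefore carried as benzyl ethers and released last under neutral conditions. The feature that makes the key step possible is that C8a is ortho to the C4 carbonyl and meta to both ring A alkoxy groups. A fluorine placed on C8a alone is thus activated for addition–elimination, and it is the only place where the enolate oxygen of an open 1,3-diketone can close.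

## Retrosynthesis

Cutting the three O–CH2Ph bonds of 21 leads to tribenzyl ether 20. Benzyl is preferred to methyl or isopropyl ethers, whose removal needs Lewis acids that also attack the C3 methoxy, and to silyl ethers, which would not survive the basic ring closure. The skeleton is unchanged, but 20 has no acidic or oxidisable phenol. The forward step must remove three benzyl groups and leave the C2–C3 double bond and the C4 carbonyl alone.

In 20 the O1–C8a bond is cut, giving the open 2-methoxy-1,3-diketone 17 with fluorine on C8a. The neighbouring cut at O1–C2 would need a ring A ketone flanked by two oxygens, told apart by protecting groups only, and would bring back the 6-methyl/8-methyl ambiguity under acid. A cut at C4–C4a would need a preformed aryl vinyl ether. With fluoride as the only leaving group, closure through enolate 18 and adduct 19 can go one way. Precursor 17 has lost ring C and consists of two arenes joined by a three-carbon chain. The forward reaction must make an electron-rich fluoroarene accept an enolate oxygen.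

Diketone 17 is cut between the central carbon (the later C3) and the ring B carbonyl (the later C2), giving α-methoxy ketone 11 and aroyl chloride 15. The other cut, between the central carbon and the ring A carbonyl, would use a ring A acid chloride with two ortho substituents as a hindered acyl donor. The chosen cut makes the hindered partner the nucleophile (enolate 16) and the unhindered one the electrophile. The forward reaction must acylate carbon and not oxygen.

Acid chloride 15 goes back through acid 14 to 3,5-dihydroxy-4-methoxybenzoic acid 12 by cutting the two O–benzyl bonds; benzyl ester 13 is a passing intermediate. Only routine alkylation, saponification and chloride formation are asked for.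

Ketone 11 is cut at the aryl–carbonyl bond (C4–C4a) into arene 6 and Weinreb amide 8, which comes from methoxyacetyl chloride 7. An electrophilic acylation of 6 would have to choose between two activated positions under Lewis acids that endanger the benzyl ether. Deprotonation uses the fluorine instead: the C–H between fluorine and benzyloxy is the only one acidic enough for a lithium amide, giving aryllithium 9, and adduct 10 keeps the ketone masked until work-up. Arene 6 is a simple tetrasubstituted benzene. The forward step needs site-selective lithiation at low temperature without loss of LiF.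

Arene 6 is traced to 3-fluoro-5-methoxyphenol 1. The O–benzyl bond is exchanged for O–silyl (4, through phenolate 5), then the C8–CH3 bond is cut (4 to 2, through aryllithium 3), then the O–Si bond. Methylation of a benzyl ether could not distinguish the two fluorine-flanked C–H bonds, whereas the triisopropylsilyl ether 2 screens both of its neighbours and leaves only the position between fluorine and methoxy open. An iridium-catalysed C–H borylation and oxidation of a simpler fluoro(methoxy)toluene would also reach this pattern, but such catalysts also borylate next to fluorine. Phenol 1 already holds fluorine and the two oxygens in the required 1,3,5 arrangement.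

## Roads not taken

Alternative 1: Ring A is cut across C8–C8a, C6–C7 and C4a–C8a into 3-(benzyloxy)cyclobut-2-en-1-one A1 and 1-methoxyprop-1-yne A2. On heating, A1 should open to a vinylketene, add A2 in a [2+2] sense, open again and close by 6π electrocyclisation to give 5-(benzyloxy)-3-methoxy-2-methylphenol A3.
- Merits: one pericyclic cascade places hydroxyl, methyl, methoxy and benzyloxy unambiguously, the future O1 is already on C8a, and no organolithium site selectivity is needed. In fixing the ring A pattern this road is at least as secure as the chosen one, which relies on relative C–H acidities in two metalations.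
- Weak points: neither A1 nor A2 is a catalogue compound, A2 is volatile, and A1 is a vinylogous ester whose ring opening needs forcing conditions. After A3, the ring A ketone must still be put ortho to the hydroxyl, in competition with the more electron-rich position between the two ethers (para to the hydroxyl). Ring C then needs O-aroylation, acyl migration and cyclodehydration.
- Comparison: the chosen plan sets against it purchasable starting materials, direct installation of the acyl group at C4a by the same fluorine that later leaves, and two steps from ketone 11 to the flavone.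

Alternative 2: The C4–C4a bond is cut, leading to (2E)-2-methoxy-3-[4-methoxy-3,5-di(propan-2-yloxy)phenyl]-3-[3-methoxy-2-methyl-5-(propan-2-yloxy)phenoxy]prop-2-enoic acid A4, in which O1 already links ring A to C2. Activation of A4 as a mixed anhydride should acylate the only free position ortho to the aryloxy oxygen and give the tri-isopropyl flavone A5.
- Merits: the closure is as unambiguous as the chosen one, because the methyl group blocks the other ortho position; the ring attacked carries three oxygen donors; and no carbon–fluorine chemistry is needed.
- Weak points: A4 is a tetrasubstituted alkene that must have carboxyl and aryloxy cis, and it has no short synthesis. It also presupposes a differentiated ring A phenol of the A3 type, so the ring A problem is moved and not solved. The isopropyl ethers dictated by the acidic closure need a boron halide for removal, which puts the C3 methoxy at risk.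
- Comparison: the chosen plan offers a shorter path to its cyclisation precursor and a neutral final deprotection.

Alternative 3: The C7–C8 bond of ring A is cut, leading to methyl 3-{2-[3,5-bis(benzyloxy)-4-methoxyphenyl]-6-ethyl-3-methoxy-4-oxo-4H-pyran-5-yl}-3-oxopropanoate A6. A strong lithium amide base should turn the ethyl group into a vinylogous carbanion that attacks the ester and, after tautomerisation, gives 2-[3,5-bis(benzyloxy)-4-methoxyphenyl]-5,7-dihydroxy-3-methoxy-8-methyl-4H-chromen-4-one A7.
- Merits: the methyl position is fixed by constitution. Ring A needs no protecting group, since the chelated C5 hydroxyl of A7 lets the C7 hydroxyl be methylated selectively; in this respect the road is better than the chosen one.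
- Weak points: the most acidic site of A6 is the CH2 of the keto ester, whose enolate deactivates the ester, so a polyanion is needed. The fully substituted pyranone A6 has no concise synthesis and would cost more steps than the whole chosen route.
- Comparison: the chosen plan accepts one more benzyl ether in exchange for simple building blocks and a convergent assembly.

Key step: step 9

Remark: 3-fluoro-5-methoxyphenol 1 is taken to be purchasable; diketone 17 is drawn in the diketo form, but it will exist with its enol and its C2 centre is racemic and labile, which is of no consequence because that carbon becomes trigonal C3 in step 9.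

## Route

Step 1
Reactants: 1 3-fluoro-5-methoxyphenol
Product: 2 (3-fluoro-5-methoxyphenoxy)tri(propan-2-yl)silane
Conditions: iPr3SiCl, imidazole, DMF, rt
Reagents that add atoms: chlorotri(propan-2-yl)silane, CC(C)[Si](Cl)(C(C)C)C(C)C
Why: Silylation of a phenol with a silyl chloride and imidazole is routine; the triisopropylsilyl ether is stable to alkyllithiums and screens both positions next to its oxygen in the following metalation.

Step 2
Reactants: 2 (3-fluoro-5-methoxyphenoxy)tri(propan-2-yl)silane
Product: 4 (3-fluoro-5-methoxy-4-methylphenoxy)tri(propan-2-yl)silane, via aryllithium 3 (not isolated)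
Conditions: sec-BuLi, THF, −78 °C; then MeI, −78 °C to rt
Reagents that add atoms: iodomethane, CI
Why: Directed ortho-metalation: the C–H between fluorine and methoxy is acidified by both neighbours, whereas the two C–H bonds next to the silyloxy group are screened by the isopropyl groups, so 3 should form at this carbon alone and be methylated by SN2 attack on iodomethane; holding 3 at −78 °C prevents loss of LiF.

Step 3
Reactants: 4 (3-fluoro-5-methoxy-4-methylphenoxy)tri(propan-2-yl)silane
Product: 6 1-(benzyloxy)-3-fluoro-5-methoxy-4-methylbenzene, via tetrabutylammonium phenolate 5 (not isolated)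
Conditions: Bu4NF, THF, 0 °C; then BnBr, 0 °C to rt
Reagents that add atoms: benzyl bromide, BrCc1ccccc1
Why: Fluoride cleaves the Si–O bond and leaves the loosely ion-paired phenolate 5, which is benzylated in the same flask (Williamson ether synthesis); the benzyl ether is needed from here on because it supports lithiation at its ortho position and is removable by hydrogenolysis.

Step 4
Reactants: 7 methoxyacetyl chloride
Product: 8 N,2-dimethoxy-N-methylacetamide
Conditions: MeNHOMe·HCl, Et3N, CH2Cl2, 0 °C to rt
Reagents that add atoms: N,O-dimethylhydroxylamine hydrochloride, CNOC.Cl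
Why: Acylation of N,O-dimethylhydroxylamine by an acid chloride with a tertiary amine as acid scavenger (Weinreb amide formation).

Step 5
Reactants: 6 1-(benzyloxy)-3-fluoro-5-methoxy-4-methylbenzene; 8 N,2-dimethoxy-N-methylacetamide
Product: 11 1-[6-(benzyloxy)-2-fluoro-4-methoxy-3-methylphenyl]-2-methoxyethan-1-one, via aryllithium 9 (not isolated), via lithium aminal alkoxide 10 (not isolated)
Conditions: LiN(iPr)2, THF, −78 °C; then 8, −78 to −50 °C; then 1 M HCl
Reagents that add atoms: none
Why: Directed ortho-metalation followed by Weinreb ketone synthesis: the lithium amide should remove only the proton flanked by fluorine and benzyloxy, since the proton between the two ethers is too weakly acidic for an amide base at −78 °C and LiN(iPr)2 leaves the benzylic CH2 alone; 9 adds to 8 to give the chelated adduct 10, which releases the ketone only on acidic work-up, so no second addition occurs.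

Step 6
Reactants: 12 3,5-dihydroxy-4-methoxybenzoic acid
Product: 14 3,5-bis(benzyloxy)-4-methoxybenzoic acid, via benzyl ester 13 (not isolated)
Conditions: BnBr, K2CO3, DMF, 60 °C; then NaOH, H2O–MeOH, 65 °C; then HCl
Reagents that add atoms: benzyl bromide, BrCc1ccccc1; sodium hydroxide, [Na+].[OH-]
Why: Williamson alkylation of both phenols and the carboxylate gives benzyl ester 13, which is saponified in the same operation; aryl benzyl ethers are inert to aqueous hydroxide.

Step 7
Reactants: 14 3,5-bis(benzyloxy)-4-methoxybenzoic acid
Product: 15 3,5-bis(benzyloxy)-4-methoxybenzoyl chloride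
Conditions: (COCl)2, cat. DMF, CH2Cl2, 0 °C to rt
Reagents that add atoms: oxalyl chloride, ClC(=O)C(Cl)=O
Why: Standard conversion of a carboxylic acid into its chloride with oxalyl chloride under catalysis by DMF; aryl benzyl ethers tolerate the conditions.

Step 8
Reactants: 11 1-[6-(benzyloxy)-2-fluoro-4-methoxy-3-methylphenyl]-2-methoxyethan-1-one; 15 3,5-bis(benzyloxy)-4-methoxybenzoyl chloride
Product: 17 1-[6-(benzyloxy)-2-fluoro-4-methoxy-3-methylphenyl]-3-[3,5-bis(benzyloxy)-4-methoxyphenyl]-2-methoxypropane-1,3-dione, via lithium enolate 16 (not isolated)
Conditions: LiN(SiMe3)2 (2.1 equiv), THF–toluene, −78 °C; then 15, −78 to 0 °C; then 1 M HCl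
Reagents that add atoms: none
Why: Claisen-type C-acylation of a ketone lithium enolate with an aroyl chloride: the tightly bound lithium of chelated enolate 16 favours reaction at carbon, and the second equivalent of base converts the more acidic product into its enolate, which stops further acylation; the new C2 centre is labile and disappears in step 9.

Step 9
Reactants: 17 1-[6-(benzyloxy)-2-fluoro-4-methoxy-3-methylphenyl]-3-[3,5-bis(benzyloxy)-4-methoxyphenyl]-2-methoxypropane-1,3-dione
Product: 20 5-(benzyloxy)-2-[3,5-bis(benzyloxy)-4-methoxyphenyl]-3,7-dimethoxy-8-methyl-4H-chromen-4-one, via potassium enolate 18 (not isolated), via fluoride adduct 19 (not isolated)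
Conditions: K2CO3, dry DMF, 80 °C
Reagents that add atoms: none
Why: K2CO3 removes the doubly activated proton of 17 and gives the delocalised enolate 18. The oxygen on the ring B side of 18 adds to C8a, the fluorine-bearing carbon ortho to the ring A ketone, to give the cyclohexadienyl anion 19, whose charge lies on C4a, C6 and C8 and is taken up by the C4 carbonyl; loss of fluoride from 19 restores the arene and completes pyranone ring C (addition–elimination, SNAr). The closest known reaction type is the base-mediated cyclisation of 1-(2-fluorophenyl)-1,3-diketones to chromones and flavones. Ring C closes as a six-membered ring onto a trigonal carbon, 6-exo-trig when the C8–C8a bond of the arene is taken as the bond attacked and equally describable as a 6-endo oxa-Michael addition to the C4a–C8a bond of a vinylogous acyl fluoride; both modes are favourable. No stereocentre is formed, and the labile centre of 17 becomes trigonal C3. The step needs O1 to bond to C8a and not to C5: fluoride is the only competent leaving group, and attack by the central carbon or by the ring A oxygen would need a four-membered ring. The alkoxy groups on C5 and C7 are meta to C8a and place no lone-pair density on the carbons that carry the charge of 19, while fluorine makes C8a the most electrophilic ring carbon. Dry DMF leaves the enolate oxygen poorly solvated and keeps out hydroxide, the agent of retro-Claisen cleavage.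

Step 10
Reactants: 20 5-(benzyloxy)-2-[3,5-bis(benzyloxy)-4-methoxyphenyl]-3,7-dimethoxy-8-methyl-4H-chromen-4-one
Product: 21 2-(3,5-dihydroxy-4-methoxyphenyl)-5-hydroxy-3,7-dimethoxy-8-methyl-4H-chromen-4-one
Conditions: H2 (1 atm), 10% Pd/C, EtOAc–MeOH, rt
Reagents that add atoms: none
Why: Catalytic hydrogenolysis of aryl benzyl ethers over palladium; the neutral conditions should leave the three methyl ethers, the C4 carbonyl and the conjugated C2–C3 double bond untouched, and the product is the target.

## Compound list

1 | 3-fluoro-5-methoxyphenol | COc1cc(O)cc(F)c1 | starting material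
2 | (3-fluoro-5-methoxyphenoxy)tri(propan-2-yl)silane | COc1cc(F)cc(O[Si](C(C)C)(C(C)C)C(C)C)c1 | intermediate
3 | [2-fluoro-6-methoxy-4-{[tri(propan-2-yl)silyl]oxy}phenyl]lithium | COc1cc(O[Si](C(C)C)(C(C)C)C(C)C)cc(F)c1[Li] | intermediate (not isolated)
4 | (3-fluoro-5-methoxy-4-methylphenoxy)tri(propan-2-yl)silane | COc1cc(O[Si](C(C)C)(C(C)C)C(C)C)cc(F)c1C | intermediate
5 | tetrabutylammonium 3-fluoro-5-methoxy-4-methylphenolate | CCCC[N+](CCCC)(CCCC)CCCC.COc1cc([O-])cc(F)c1C | intermediate (not isolated)
6 | 1-(benzyloxy)-3-fluoro-5-methoxy-4-methylbenzene | COc1cc(OCc2ccccc2)cc(F)c1C | intermediate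
7 | methoxyacetyl chloride | COCC(Cl)=O | starting material
8 | N,2-dimethoxy-N-methylacetamide | COCC(=O)N(C)OC | intermediate
9 | [6-(benzyloxy)-2-fluoro-4-methoxy-3-methylphenyl]lithium | [Li]c1c(F)c(C)c(OC)cc1OCc1ccccc1 | intermediate (not isolated)
10 | lithium 1-[6-(benzyloxy)-2-fluoro-4-methoxy-3-methylphenyl]-2-methoxy-1-[methoxy(methyl)amino]ethan-1-olate (racemic) | [Li+].[O-]C(COC)(N(C)OC)c1c(F)c(C)c(OC)cc1OCc1ccccc1 | intermediate (not isolated)
11 | 1-[6-(benzyloxy)-2-fluoro-4-methoxy-3-methylphenyl]-2-methoxyethan-1-one | COCC(=O)c1c(F)c(C)c(OC)cc1OCc1ccccc1 | intermediate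
12 | 3,5-dihydroxy-4-methoxybenzoic acid | COc1c(O)cc(cc1O)C(O)=O | starting material
13 | benzyl 3,5-bis(benzyloxy)-4-methoxybenzoate | COc1c(OCc2ccccc2)cc(cc1OCc1ccccc1)C(=O)OCc1ccccc1 | intermediate (not isolated)
14 | 3,5-bis(benzyloxy)-4-methoxybenzoic acid | COc1c(OCc2ccccc2)cc(cc1OCc1ccccc1)C(O)=O | intermediate
15 | 3,5-bis(benzyloxy)-4-methoxybenzoyl chloride | COc1c(OCc2ccccc2)cc(cc1OCc1ccccc1)C(Cl)=O | intermediate
16 | lithium (Z)-1-[6-(benzyloxy)-2-fluoro-4-methoxy-3-methylphenyl]-2-methoxyethen-1-olate (geometry expected from lithium chelation) | [Li+].[O-]/C(=C\OC)c1c(F)c(C)c(OC)cc1OCc1ccccc1 | intermediate (not isolated)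
17 | 1-[6-(benzyloxy)-2-fluoro-4-methoxy-3-methylphenyl]-3-[3,5-bis(benzyloxy)-4-methoxyphenyl]-2-methoxypropane-1,3-dione (racemic, C2 labile) | COc1cc(OCc2ccccc2)c(C(=O)C(OC)C(=O)c2cc(OCc3ccccc3)c(OC)c(OCc3ccccc3)c2)c(F)c1C | intermediate
18 | potassium 3-[6-(benzyloxy)-2-fluoro-4-methoxy-3-methylphenyl]-1-[3,5-bis(benzyloxy)-4-methoxyphenyl]-2-methoxy-3-oxoprop-1-en-1-olate (delocalised, one resonance form drawn) | [K+].[O-]C(=C(OC)C(=O)c1c(F)c(C)c(OC)cc1OCc1ccccc1)c1cc(OCc2ccccc2)c(OC)c(OCc2ccccc2)c1 | intermediate (not isolated)
19 | potassium 5-(benzyloxy)-2-[3,5-bis(benzyloxy)-4-methoxyphenyl]-8a-fluoro-3,7-dimethoxy-8-methyl-8aH-chromen-4-olate (racemic) | [K+].[O-]C1=C2C(OCc3ccccc3)=CC(OC)=C(C)C2(F)OC(c2cc(OCc3ccccc3)c(OC)c(OCc3ccccc3)c2)=C1OC | intermediate (not isolated)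
20 | 5-(benzyloxy)-2-[3,5-bis(benzyloxy)-4-methoxyphenyl]-3,7-dimethoxy-8-methyl-4H-chromen-4-one | COc1cc(OCc2ccccc2)c2c(=O)c(OC)c(-c3cc(OCc4ccccc4)c(OC)c(OCc4ccccc4)c3)oc2c1C | intermediate
21 | 2-(3,5-dihydroxy-4-methoxyphenyl)-5-hydroxy-3,7-dimethoxy-8-methyl-4H-chromen-4-one | COc1cc(O)c2c(=O)c(OC)c(-c3cc(O)c(OC)c(O)c3)oc2c1C | target

## Step count and risks

Total step count: 10. Longest linear sequence: 7 steps (steps 1, 2, 3, 5, 8, 9 and 10).

Step 9 (key step). The most likely failure is slow addition of the stabilised enolate oxygen to a fluoroarene that is electron-rich, flanked by a methyl group and attached to a ketone twisted out of the ring plane. At the temperatures then needed, retro-Claisen cleavage of the 2-methoxy-1,3-diketone by traces of hydroxide could overtake ring closure. The fallback sets out from ketone 11 and makes the same C8a–oxygen bond intermolecularly, where the ketone is a neutral acceptor and the nucleophile is stronger. Acetohydroxamic acid and K2CO3 in DMSO should displace fluoride and, after fragmentation of the O-aryl hydroxamate, give 1-[6-(benzyloxy)-2-hydroxy-4-methoxy-3-methylphenyl]-2-methoxyethan-1-one F1. Aroylation of this phenol with 15 in pyridine should give 3-(benzyloxy)-5-methoxy-2-(methoxyacetyl)-6-methylphenyl 3,5-bis(benzyloxy)-4-methoxybenzoate F2. Baker–Venkataraman rearrangement with KOH in pyridine should give 1-[6-(benzyloxy)-2-hydroxy-4-methoxy-3-methylphenyl]-3-[3,5-bis(benzyloxy)-4-methoxyphenyl]-2-methoxypropane-1,3-dione F3. Cyclodehydration with TsOH in warm toluene closes O1–C2 and comes back to the route at 20. Because the fluorine marked C8a, only one phenol is free and the closure remains unambiguous.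

Step 5. Deprotonation may be incomplete or may stray to the position between the two ethers, the lithiated arene may lose LiF to an aryne if the temperature rises, and proton transfer from the CH2 of 8 may quench 9. The fallback sets out from 6 and replaces deprotonation by electrophilic substitution and halogen–metal exchange. NBS in MeCN should brominate the carbon that is para to methoxy and ortho to benzyloxy, the less hindered of the two activated positions, to give 1-(benzyloxy)-2-bromo-3-fluoro-5-methoxy-4-methylbenzene F4. Exchange with n-BuLi at −78 °C comes back to the route at aryllithium 9, which is acylated with 8 to 11 as before.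

Step 8. Acylation on the enolate oxygen, or a second acylation, may compete with the wanted C-acylation, because the enolate carbon is substituted and hindered. The fallback sets out from 15 and 11 and forms the same carbon–carbon bond by aldol addition, which cannot occur on oxygen. Reduction of 15 with LiAlH(OtBu)3 at −78 °C should give 3,5-bis(benzyloxy)-4-methoxybenzaldehyde F5. Addition of enolate 16 to it should give 1-[6-(benzyloxy)-2-fluoro-4-methoxy-3-methylphenyl]-3-[3,5-bis(benzyloxy)-4-methoxyphenyl]-3-hydroxy-2-methoxypropan-1-one F6 as a mixture of diastereomers. Oxidation with Dess–Martin periodinane comes back to the route at 17.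

Step 10. Partial saturation of the C2–C3 double bond, or stalling before the last benzyl ether is cleaved, would give mixtures that are hard to separate from the polar target. The fallback sets out from 20 and replaces hydrogenolysis by Lewis-acid debenzylation with BCl3 and pentamethylbenzene as cation scavenger in CH2Cl2 at −78 °C, a temperature at which aryl methyl ethers are expected to persist. It arrives directly at 21 and makes no new compound (F0).

## Further compounds

F1 | step 9 | 1-[6-(benzyloxy)-2-hydroxy-4-methoxy-3-methylphenyl]-2-methoxyethan-1-one | COCC(=O)c1c(O)c(C)c(OC)cc1OCc1ccccc1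
F2 | step 9 | 3-(benzyloxy)-5-methoxy-2-(methoxyacetyl)-6-methylphenyl 3,5-bis(benzyloxy)-4-methoxybenzoate | COCC(=O)c1c(OC(=O)c2cc(OCc3ccccc3)c(OC)c(OCc3ccccc3)c2)c(C)c(OC)cc1OCc1ccccc1
F3 | step 9 | 1-[6-(benzyloxy)-2-hydroxy-4-methoxy-3-methylphenyl]-3-[3,5-bis(benzyloxy)-4-methoxyphenyl]-2-methoxypropane-1,3-dione (racemic, C2 labile) | COc1cc(OCc2ccccc2)c(C(=O)C(OC)C(=O)c2cc(OCc3ccccc3)c(OC)c(OCc3ccccc3)c2)c(O)c1C
F4 | step 5 | 1-(benzyloxy)-2-bromo-3-fluoro-5-methoxy-4-methylbenzene | COc1cc(OCc2ccccc2)c(Br)c(F)c1C
F5 | step 8 | 3,5-bis(benzyloxy)-4-methoxybenzaldehyde | COc1c(OCc2ccccc2)cc(C=O)cc1OCc1ccccc1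
F6 | step 8 | 1-[6-(benzyloxy)-2-fluoro-4-methoxy-3-methylphenyl]-3-[3,5-bis(benzyloxy)-4-methoxyphenyl]-3-hydroxy-2-methoxypropan-1-one (racemic mixture of diastereomers) | COc1cc(OCc2ccccc2)c(C(=O)C(OC)C(O)c2cc(OCc3ccccc3)c(OC)c(OCc3ccccc3)c2)c(F)c1C
F0 | step 10 | none | none
A1 | alternative 1 | 3-(benzyloxy)cyclobut-2-en-1-one | O=C1CC(OCc2ccccc2)=C1
A2 | alternative 1 | 1-methoxyprop-1-yne | COC#CC
A3 | alternative 1 | 5-(benzyloxy)-3-methoxy-2-methylphenol | COc1cc(OCc2ccccc2)cc(O)c1C
A4 | alternative 2 | (2E)-2-methoxy-3-[4-methoxy-3,5-di(propan-2-yloxy)phenyl]-3-[3-methoxy-2-methyl-5-(propan-2-yloxy)phenoxy]prop-2-enoic acid | OC(=O)/C(OC)=C(\Oc1cc(OC(C)C)cc(OC)c1C)c1cc(OC(C)C)c(OC)c(OC(C)C)c1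
A5 | alternative 2 | 2-[4-methoxy-3,5-di(propan-2-yloxy)phenyl]-3,7-dimethoxy-8-methyl-5-(propan-2-yloxy)-4H-chromen-4-one | COc1cc(OC(C)C)c2c(=O)c(OC)c(-c3cc(OC(C)C)c(OC)c(OC(C)C)c3)oc2c1C
A6 | alternative 3 | methyl 3-{2-[3,5-bis(benzyloxy)-4-methoxyphenyl]-6-ethyl-3-methoxy-4-oxo-4H-pyran-5-yl}-3-oxopropanoate | CCc1oc(-c2cc(OCc3ccccc3)c(OC)c(OCc3ccccc3)c2)c(OC)c(=O)c1C(=O)CC(=O)OC
A7 | alternative 3 | 2-[3,5-bis(benzyloxy)-4-methoxyphenyl]-5,7-dihydroxy-3-methoxy-8-methyl-4H-chromen-4-one | Cc1c(O)cc(O)c2c(=O)c(OC)c(-c3cc(OCc4ccccc4)c(OC)c(OCc4ccccc4)c3)oc12
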